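## Retrosynthetic overview

1. The butenolide is attached last: the C12–C13 bond comes from a B-alkyl Suzuki coupling of a 9β-vinyl carbinol with 3-bromofuran-2(5H)-one. The vinyl carbinol comes from a C9 ketone, the 6β-acetate from a 6α-alcohol by oxidation and reduction, and the C4 gem-dimethyl group from a C3=C4(Me) alkene by hydromethylation.
2. Both carbocycles are made in one intramolecular Diels–Alder reaction of an acyclic trienone: dienophile C1=C10 (isopropenyl ketone) plus diene C2=C3–C4(Me)=C5 forms C1–C2 and C5–C10. Rings A and B arise together; no carbocycle exists before this step.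
3. Enabling feature: C9 of ring B, the carbinol carbon next to quaternary C10, can be carried as a ketone that activates C1=C10 and lies inside the four-atom tether C6–C9. C4 of ring A can be carried as an sp2 carbon with one methyl, and that methyl, cis to the oxygenated C6, steers the cycloaddition by allylic strain.
4. The trienone comes from a trans-α-methyl-γ-dienyl-γ-butyrolactone and isopropenyllithium. The lactone comes from (5S)-5-(hydroxymethyl)oxolan-2-one (the one bought stereocenter, future C6) by oxidation, two Wittig reactions and enolate methylation (C8).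
5. Stereochemical relay: C6 → C8 → C5 and C10 (key step) → C9 → C6 (reset by hydride from the α face).

Key step: step 5

Assumption: decalin compounds are described with labdane numbering (C4 gem-dimethyl carbon, C5 ring-fusion CH, C6 oxygenated carbon, C8 methyl-bearing carbon, C9 carbinol carbon, C10 angular carbon; β is the face of the C10 methyl group), and 3-bromofuran-2(5H)-one and the formaldehyde sulfonylhydrazone of step 6 are taken as purchasable or one-step reagents.

## Route

Step 1
Reactants: 1 (5S)-5-(hydroxymethyl)oxolan-2-one; 2 2-(triphenylphosphoranylidene)propanal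
Product: 4 (2E)-2-methyl-3-[(2S)-5-oxooxolan-2-yl]prop-2-enal, via aldehyde 3 (not isolated)
Conditions: (COCl)2, DMSO, CH2Cl2, −78 °C; Et3N; then 2, −78 °C to rt
Reagents that add atoms: 2-(triphenylphosphoranylidene)propanal, CC(C=O)=P(c1ccccc1)(c1ccccc1)c1ccccc1
Why: Swern oxidation followed in the same flask by a Wittig reaction with the formyl-stabilized ylide should trap the labile α-acyloxy aldehyde as the (E)-trisubstituted enal (stabilized ylide, E-selective) without touching the bought stereocenter, which becomes C6.

Step 2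
Reactants: 4 (2E)-2-methyl-3-[(2S)-5-oxooxolan-2-yl]prop-2-enal
Product: 5 (5S)-5-[(1E)-2-methylbuta-1,3-dien-1-yl]oxolan-2-one
Conditions: Ph3PCH3Br, KN(SiMe3)2, THF, −78 °C; then 4, −78 to 0 °C
Reagents that add atoms: methyltriphenylphosphonium bromide, C[P+](c1ccccc1)(c1ccccc1)c1ccccc1.[Br-]
Why: Wittig methylenation of the enal aldehyde at low temperature should outrun attack on the lactone carbonyl and γ-deprotonation, so the (E)-diene forms with the stereocenter intact.

Step 3
Reactants: 5 (5S)-5-[(1E)-2-methylbuta-1,3-dien-1-yl]oxolan-2-one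
Product: 6 (3R,5S)-3-methyl-5-[(1E)-2-methylbuta-1,3-dien-1-yl]oxolan-2-one
Conditions: LiN(i-Pr)2, THF, −78 °C; MeI, −78 to −40 °C
Reagents that add atoms: iodomethane, CI
Why: Alkylation of the lithium enolate of a γ-substituted butyrolactone takes place on the face anti to the γ-substituent, which should set the new α-methyl center (future C8) trans to the dienyl group; the minor cis isomer would be removed by chromatography.

Step 4
Reactants: 6 (3R,5S)-3-methyl-5-[(1E)-2-methylbuta-1,3-dien-1-yl]oxolan-2-one; 7 2-bromopropene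
Product: 8 (4R,6S,7E)-6-hydroxy-2,4,8-trimethyldeca-1,7,9-trien-3-one
Conditions: 7, t-BuLi (2 equiv), Et2O, −78 °C; then 6, THF, −78 °C; AcOH, −78 °C
Reagents that add atoms: 2-bromopropene, CC(Br)=C
Why: Addition of an organolithium (from bromine–lithium exchange) to a lactone stops at the ketone stage because the lithium hemiketal alkoxide survives at −78 °C until the cold acidic quench, which should give the γ-hydroxy isopropenyl ketone with both stereocenters unchanged.

Step 5
Reactants: 8 (4R,6S,7E)-6-hydroxy-2,4,8-trimethyldeca-1,7,9-trien-3-one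
Product: 9 (2R,4S,4aS,8aS)-4-hydroxy-2,5,8a-trimethyl-3,4,4a,7,8,8a-hexahydronaphthalen-1(2H)-one
Conditions: toluene (0.01 M), BHT (cat.), 100 °C, Ar
Reagents that add atoms: none
Why: A thermal, concerted but asynchronous intramolecular [4+2] cycloaddition joins the isopropenyl ketone (C1=C10, activated by the C9 carbonyl) to the diene C2=C3–C4(Me)=C5, the C1–C2 bond forming ahead of the C5–C10 bond; the closest known type is the intramolecular Diels–Alder reaction of 1,7,9-decatrien-3-ones to octalones. Ring A (C10–C1–C2–C3–C4–C5) closes as the cyclohexene of the cycloaddition and ring B (C5–C6–C7–C8–C9–C10) closes at the same time through the four-atom tether, so the open chain becomes the decalin in one event. C5 is controlled by C6: the C4 methyl group is cis to C6 on the diene, allylic 1,3-strain keeps the C6–H bond in the diene plane, and the tether can reach only the diene face anti to the hydroxyl group, which ends up equatorial (6α) next to the 5α hydrogen; the C8 methyl group is equatorial in the same chair, so the two existing centers are matched. C10 is controlled by the exo orientation of the C9 acyl group (angular methyl endo), which gives the trans ring fusion. The step needs diene-face selectivity and exo over endo selectivity: with the C6–H bond held in the diene plane only the exo mode has a chair-like ring B in the transition state, while the endo mode needs a boat or an allylically strained rotamer, and the α-methyl group of the dienophile adds its usual preference for an exo carbonyl. The cyclic hemiketal of the γ-hydroxy enone is in equilibrium with the open form and should be drained through it.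

Step 6
Reactants: 9 (2R,4S,4aS,8aS)-4-hydroxy-2,5,8a-trimethyl-3,4,4a,7,8,8a-hexahydronaphthalen-1(2H)-one
Product: 11 (2R,4S,4aS,8aS)-4-hydroxy-2,5,5,8a-tetramethyloctahydronaphthalen-1(2H)-one, via sulfonylhydrazide 10 (not isolated)
Conditions: Fe(acac)3, PhSiH3, CH2=NNHSO2C8H17, THF/MeOH, 30 °C; then Et3N, MeOH, 60 °C
Reagents that add atoms: formaldehyde octane-1-sulfonylhydrazone, C=NNS(=O)(=O)CCCCCCCC
Why: Iron hydride hydrogen-atom transfer to the trisubstituted C3=C4 alkene gives the tertiary C4 radical, which is trapped by the formaldehyde sulfonylhydrazone and then loses sulfinate and dinitrogen on warming (Markovnikov olefin hydromethylation); no stereocenter is created because C4 becomes the gem-dimethyl carbon.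

Step 7
Reactants: 11 (2R,4S,4aS,8aS)-4-hydroxy-2,5,5,8a-tetramethyloctahydronaphthalen-1(2H)-one; 12 vinylmagnesium bromide
Product: 13 (1R,2R,4S,4aS,8aS)-1-ethenyl-2,5,5,8a-tetramethyldecahydronaphthalene-1,4-diol
Conditions: CH2=CHMgBr (3.5 equiv), CeCl3, THF, −78 to 0 °C; aq NH4Cl
Reagents that add atoms: vinylmagnesium bromide, C=C[Mg]Br
Why: Organocerium 1,2-addition suppresses enolization of the hindered C9 ketone, and, as with 2,2,6-trisubstituted cyclohexanones, the nucleophile should enter equatorially, trans to the equatorial C8 methyl group, to give the axial 9α-hydroxyl and the 9β-vinyl group.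

Step 8
Reactants: 13 (1R,2R,4S,4aS,8aS)-1-ethenyl-2,5,5,8a-tetramethyldecahydronaphthalene-1,4-diol
Product: 14 (3R,4R,4aS,8aS)-4-ethenyl-4-hydroxy-3,4a,8,8-tetramethyloctahydronaphthalen-1(2H)-one
Conditions: Dess–Martin periodinane, CH2Cl2, 0 °C to rt
Reagents that add atoms: none
Why: Dess–Martin oxidation converts the secondary 6α-carbinol into the ketone while the tertiary allylic C9 carbinol cannot react, and the non-basic medium should leave the trans ring fusion at C5 untouched.

Step 9
Reactants: 14 (3R,4R,4aS,8aS)-4-ethenyl-4-hydroxy-3,4a,8,8-tetramethyloctahydronaphthalen-1(2H)-one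
Product: 15 (1R,2R,4R,4aS,8aS)-1-ethenyl-2,5,5,8a-tetramethyldecahydronaphthalene-1,4-diol
Conditions: NaBH4, MeOH, 0 °C
Reagents that add atoms: none
Why: In this substrate-controlled borohydride reduction the β face of the 6-ketone is blocked by the syn-axial C10 and C4β methyl groups, so hydride should enter from the α face and give the axial 6β-alcohol.

Step 10
Reactants: 15 (1R,2R,4R,4aS,8aS)-1-ethenyl-2,5,5,8a-tetramethyldecahydronaphthalene-1,4-diol
Product: 16 (1R,3R,4R,4aS,8aS)-4-ethenyl-4-hydroxy-3,4a,8,8-tetramethyldecahydronaphthalen-1-yl acetate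
Conditions: Ac2O, DMAP, pyridine, 40 °C
Reagents that add atoms: acetic anhydride, CC(=O)OC(C)=O
Why: DMAP-catalyzed acylation should reach the hindered secondary axial 6β-hydroxyl but not the tertiary C9 hydroxyl.

Step 11
Reactants: 16 (1R,3R,4R,4aS,8aS)-4-ethenyl-4-hydroxy-3,4a,8,8-tetramethyldecahydronaphthalen-1-yl acetate; 17 3-bromofuran-2(5H)-one
Product: 19 3-{2-[(1R,2R,4R,4aS,8aS)-4-(acetyloxy)-1-hydroxy-2,5,5,8a-tetramethyldecahydronaphthalen-1-yl]ethyl}furan-2(5H)-one, via alkylborane 18 (not isolated)
Conditions: 9-BBN (2.5 equiv), THF, 0 to 40 °C; then 17, PdCl2(dppf), AsPh3, K3PO4, DMF/H2O, rt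
Reagents that add atoms: 3-bromofuran-2(5H)-one, O=C1OCC=C1Br
Why: Anti-Markovnikov hydroboration of the vinyl group and B-alkyl Suzuki–Miyaura coupling with the α-bromobutenolide form the C12–C13 bond and should deliver the α-substituted butenolide intact, with no stereocenter affected and the hindered acetate surviving the mild base at room temperature.

## Compound list

1 | (5S)-5-(hydroxymethyl)oxolan-2-one | O=C1CC[C@@H](CO)O1 | starting material
2 | 2-(triphenylphosphoranylidene)propanal | CC(C=O)=P(c1ccccc1)(c1ccccc1)c1ccccc1 | starting material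
3 | (2S)-5-oxooxolane-2-carbaldehyde | O=C1CC[C@@H](C=O)O1 | intermediate
4 | (2E)-2-methyl-3-[(2S)-5-oxooxolan-2-yl]prop-2-enal | O=C1CC[C@@H](/C=C(\C)C=O)O1 | intermediate
5 | (5S)-5-[(1E)-2-methylbuta-1,3-dien-1-yl]oxolan-2-one | O=C1CC[C@@H](/C=C(\C)C=C)O1 | intermediate
6 | (3R,5S)-3-methyl-5-[(1E)-2-methylbuta-1,3-dien-1-yl]oxolan-2-one (trans) | O=C1[C@H](C)C[C@@H](/C=C(\C)C=C)O1 | intermediate
7 | 2-bromopropene | CC(Br)=C | starting material
8 | (4R,6S,7E)-6-hydroxy-2,4,8-trimethyldeca-1,7,9-trien-3-one | C=C(C)C(=O)[C@H](C)C[C@H](O)/C=C(\C)C=C | intermediate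
9 | (2R,4S,4aS,8aS)-4-hydroxy-2,5,8a-trimethyl-3,4,4a,7,8,8a-hexahydronaphthalen-1(2H)-one (trans-fused; 5α-H, 6α-OH, 8α-Me, 10β-Me, C3=C4 alkene, C9 ketone) | O[C@H]1C[C@@H](C)C(=O)[C@@]2(C)CCC=C(C)[C@H]12 | intermediate
10 | alkyl sulfonylhydrazide: compound 9 with H added at C3 and a CH2NHNHSO2C8H17 group added at C4 (either C4 epimer) | O[C@H]1C[C@@H](C)C(=O)[C@@]2(C)CCCC(C)(CNNS(=O)(=O)CCCCCCCC)[C@H]12 | intermediate
11 | (2R,4S,4aS,8aS)-4-hydroxy-2,5,5,8a-tetramethyloctahydronaphthalen-1(2H)-one (6α-OH, C9 ketone) | O[C@H]1C[C@@H](C)C(=O)[C@@]2(C)CCCC(C)(C)[C@H]12 | intermediate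
12 | vinylmagnesium bromide | C=C[Mg]Br | starting material
13 | (1R,2R,4S,4aS,8aS)-1-ethenyl-2,5,5,8a-tetramethyldecahydronaphthalene-1,4-diol (6α-OH, 9α-OH, 9β-vinyl) | O[C@H]1C[C@@H](C)[C@](O)(C=C)[C@@]2(C)CCCC(C)(C)[C@H]12 | intermediate
14 | (3R,4R,4aS,8aS)-4-ethenyl-4-hydroxy-3,4a,8,8-tetramethyloctahydronaphthalen-1(2H)-one (C6 ketone) | O=C1C[C@@H](C)[C@](O)(C=C)[C@@]2(C)CCCC(C)(C)[C@H]12 | intermediate
15 | (1R,2R,4R,4aS,8aS)-1-ethenyl-2,5,5,8a-tetramethyldecahydronaphthalene-1,4-diol (6β-OH) | O[C@@H]1C[C@@H](C)[C@](O)(C=C)[C@@]2(C)CCCC(C)(C)[C@H]12 | intermediate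
16 | (1R,3R,4R,4aS,8aS)-4-ethenyl-4-hydroxy-3,4a,8,8-tetramethyldecahydronaphthalen-1-yl acetate (6β-OAc) | CC(=O)O[C@@H]1C[C@@H](C)[C@](O)(C=C)[C@@]2(C)CCCC(C)(C)[C@H]12 | intermediate
17 | 3-bromofuran-2(5H)-one | O=C1OCC=C1Br | starting material
18 | B-alkyl-9-BBN adduct of 16 (boron on the terminal carbon of the former vinyl group) | CC(=O)O[C@@H]1C[C@@H](C)[C@](O)(CCB2C3CCCC2CCC3)[C@@]2(C)CCCC(C)(C)[C@H]12 | intermediate
19 | 3-{2-[(1R,2R,4R,4aS,8aS)-4-(acetyloxy)-1-hydroxy-2,5,5,8a-tetramethyldecahydronaphthalen-1-yl]ethyl}furan-2(5H)-one, that is (5S,6R,8R,9R,10S)-6β-acetoxy-9α-hydroxylabd-13-en-16,15-olide | CC(=O)O[C@@H]1C[C@@H](C)[C@](O)(CCC2=CCOC2=O)[C@@]2(C)CCCC(C)(C)[C@H]12 | target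

## Step count and risks

Total step count: 11. Longest linear sequence: 11 steps (from 1).

Steps most likely to fail:

1. Step 5. The cycloaddition may lose exo selectivity (endo mode, cis-fused adduct) or diene-face selectivity, or the open-chain hydroxy enone may be diverted through its hemiketal and dehydrate. The fallback sets out from 8 and changes to a Lewis-acid-promoted cyclization of a protected substrate. Silylation (TBSOTf, 2,6-lutidine, CH2Cl2, −78 °C) would give (4R,6S,7E)-6-[(tert-butyldimethylsilyl)oxy]-2,4,8-trimethyldeca-1,7,9-trien-3-one F1, which cannot form a hemiketal and whose larger silyloxy group raises the allylic-strain penalty of the unwanted rotamers. Cyclization of F1 at −78 to −20 °C with the bulky Lewis acid aluminium tris(2,6-diphenylphenoxide) in CH2Cl2, whose aryl pocket around the complexed C9 carbonyl disfavours the endo mode, should give the tert-butyldimethylsilyl ether of 9 F2. Bu4NF in THF would return to 9.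

2. Step 7. The nucleophile may approach the C9 carbonyl from the α face (axial attack, wrong C9 epimer), or the ketone may simply enolize toward C8. The fallback sets out from 11 and builds the carbinol from an exocyclic alkene. Wittig methylenation (Ph3PCH3Br, KOt-Bu, toluene, 90 °C) would give 4,4,8α,10β-tetramethyl-9-methylidene-trans-decalin-6α-ol F3. Epoxidation with mCPBA (NaHCO3, CH2Cl2, 0 °C) should occur on the α face, anti to the axial C10 methyl group, to give the 9α,11-epoxide (spiro-oxirane, oxygen α) F4. Excess dimethylsulfonium methylide (Me3SI, n-BuLi, THF, −10 °C to rt) opens the oxirane at its CH2 carbon and then eliminates dimethyl sulfide (one-carbon homologation of an epoxide to an allylic alcohol), which comes back to the route at 13.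

3. Step 6. The hindered tertiary C4 radical may be reduced before C–C bond formation, giving net hydrogenation instead of hydromethylation. The fallback sets out from 9 and uses cyclopropanation and hydrogenolysis. Hydroxyl-assisted Simmons–Smith cyclopropanation (Et2Zn, CH2I2, CH2Cl2, 0 °C) would give the 3α,4α-methano (cyclopropane) derivative of 9 F5. Hydrogenolysis of its least substituted bond C3–CH2 (H2 1 atm, PtO2, AcOH, rt, stopped when the cyclopropane is consumed so that the hindered C9 ketone is spared) comes back to the route at 11.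

Further compounds
F1 | step 5 | (4R,6S,7E)-6-[(tert-butyldimethylsilyl)oxy]-2,4,8-trimethyldeca-1,7,9-trien-3-one | C=C(C)C(=O)[C@H](C)C[C@H](O[Si](C)(C)C(C)(C)C)/C=C(\C)C=C
F2 | step 5 | tert-butyldimethylsilyl ether of 9 (6α-silyloxy, trans-fused) | CC(C)(C)[Si](C)(C)O[C@H]1C[C@@H](C)C(=O)[C@@]2(C)CCC=C(C)[C@H]12
F3 | step 7 | 4,4,8α,10β-tetramethyl-9-methylidene-trans-decalin-6α-ol | O[C@H]1C[C@@H](C)C(=C)[C@@]2(C)CCCC(C)(C)[C@H]12
F4 | step 7 | 9α,11-epoxide of F3 (spiro-oxirane at C9, oxygen α) | O[C@H]1C[C@@H](C)[C@]3(CO3)[C@@]2(C)CCCC(C)(C)[C@H]12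
F5 | step 6 | 3α,4α-methano (cyclopropane) derivative of 9 | O[C@H]1C[C@@H](C)C(=O)[C@@]2(C)CC[C@H]3C[C@@]3(C)[C@H]12
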